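**Retrosynthetic overview**
1. Target 24 ⇒ O-methylation at the lactone oxygen of the 3-substituted 4-hydroxy-5-methylcoumarin 22; the C1–aryl bond of 22 ⇒ lactol 13 + coumarin 21 (dehydrative C-alkylation).
2. Dihydropyran ring of 13 ⇒ amine-catalysed Michael addition/hemiacetalisation of enal 7 with 1,2-diketone 11 (C4a–C4 and O–C1 bonds).
3. Cyclopentene 7 ⇒ key ring contraction (bromohydrin semipinacol 1,2-alkyl shift, then loss of acetate) of epoxycyclohexyl acetate 4 ⇒ copper-catalysed kinetic resolution of vinyl oxirane 1.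
4. 11 ⇒ alkyne alkylation/oxidation; 21 ⇒ pentane-2,4-dione + crotonaldehyde benzannulation, then carbonate ring closure.
5. Ring order: cyclohexene (bought) → cyclopentene (contraction) → dihydropyran; separately benzene ring → pyranone; the two halves are joined at C1 last.

Assumption: the SMILES is read as the (1R,4aS,7S,7aR) isomer; all numbered starting materials are taken as commercial, 1 as the racemate.

**Step 1**
Reactants: 1 rac-7-oxabicyclo[4.1.0]hept-2-ene
Product: 2 (1S,4S)-4-methylcyclohex-2-en-1-ol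
Conditions: Me2Zn (0.55 equiv), Cu(OTf)2 (1.5 mol%), BINOL-derived bis(1-phenylethyl)amine phosphoramidite (3 mol%; the antipode that consumes (1R,6S)-1), PhMe, −10 °C; sat. aq. NH4Cl
Reagents that add atoms: dimethylzinc C[Zn]C
Why: Copper-catalysed anti-SN2' allylic alkylation of a vinyl oxirane by a dialkylzinc, run as a kinetic resolution, delivers methyl to the alkene terminus of (1R,6S)-1 on the face opposite the oxirane oxygen, which sets the methyl-bearing centre (the later C7, S) and the trans-1,4 relationship, while unreacted ent-1 is distilled off.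

**Step 2**
Reactants: 2 (1S,4S)-4-methylcyclohex-2-en-1-ol
Product: 4 (1S,2S,3R,4S)-2,3-epoxy-4-methylcyclohexyl acetate, via epoxy alcohol 3 (not isolated)
Conditions: mCPBA, CH2Cl2, 0 °C; then pyridine, Ac2O, DMAP (cat.), rt
Reagents that add atoms: mCPBA (3-chloroperoxybenzoic acid) OOC(=O)c1cccc(Cl)c1; acetic anhydride CC(=O)OC(C)=O
Why: Henbest hydroxyl-directed peracid epoxidation places the oxirane cis to OH (anti to the methyl group), and acetylation in the same flask turns the hydroxyl into a non-donating group that later leaves as acetate.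

**Step 3**
Reactants: 4 (1S,2S,3R,4S)-2,3-epoxy-4-methylcyclohexyl acetate
Product: 7 (5S)-5-methylcyclopent-1-ene-1-carbaldehyde, via bromohydrin alkoxide 5 (not isolated), via acetoxy aldehyde 6 (not isolated)
Conditions: LiBr·HMPA (30 mol%), PhMe, 80 °C; then DBU (1.2 equiv), rt
Reagents that add atoms: none
Why: Key ring contraction by the lithium-salt-catalysed epoxide-to-aldehyde rearrangement (bromohydrin semipinacol): bromide opens the oxirane trans-diaxially at the carbon remote from OAc, the alkoxide then pushes the antiperiplanar ring bond onto the bromide-bearing carbon (1,2-alkyl shift, six- to five-membered ring), opening at the other oxirane carbon converges on the same β-acetoxy aldehyde, and E1cB loss of acetate gives the conjugated enal, so the only surviving stereocentre is the untouched methyl-bearing carbon.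

**Step 4**
Reactants: 8 4-methylpent-1-yne
Product: 10 6-methylhept-3-yne, via lithium acetylide 9 (not isolated)
Conditions: n-BuLi, THF, −78 °C; EtI, DMPU, −78 °C → rt
Reagents that add atoms: iodoethane CCI
Why: SN2 alkylation of a lithium acetylide with a primary iodide.

**Step 5**
Reactants: 10 6-methylhept-3-yne
Product: 11 6-methylheptane-3,4-dione
Conditions: RuO2·xH2O (2 mol%), NaIO4 (2.2 equiv), EtOAc/MeCN/H2O, rt
Reagents that add atoms: sodium periodate [Na+].[O-]I(=O)(=O)=O
Why: RuO4 generated from catalytic RuO2 and periodate oxidises a dialkyl alkyne to the 1,2-diketone without C–C cleavage under these biphasic conditions (ruthenium-catalysed alkyne oxidation).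

**Step 6**
Reactants: 7 (5S)-5-methylcyclopent-1-ene-1-carbaldehyde; 11 6-methylheptane-3,4-dione
Product: 13 1-[(4aS,7S,7aR)-1-hydroxy-4,7-dimethyl-1,4a,5,6,7,7a-hexahydrocyclopenta[c]pyran-3-yl]-3-methylbutan-1-one, via keto aldehyde 12 (not isolated)
Conditions: (R)-2-[diphenyl(trimethylsilyloxy)methyl]pyrrolidine (20 mol%), PhCO2H (20 mol%), 11 (1.5 equiv), PhMe, rt
Reagents that add atoms: none
Why: Proposed new method: iminium-catalysed conjugate addition of an acyclic, unsymmetrical 1,2-diketone to an α-branched cyclic enal followed by hemiacetalisation — the enol of 11 on its less hindered ethyl side adds to the β-carbon (C4a) of the iminium ion of 7 anti to the C7 methyl group (reinforced by the (R)-catalyst as the matched pair in the E, s-trans iminium model), the resulting aldehyde is epimerisable at C7a through its enamine and is drained as the cis-fused lactol by the diosphenol OH, which forms the C4a–C4 bond and the dihydropyran ring and sets C4a (S) and C7a (R); the closest known reaction is the diarylprolinol silyl ether catalysed Michael addition/hemiacetalisation of cyclic 1,2-diones with β-substituted enals.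

**Step 7**
Reactants: 14 pentane-2,4-dione; 15 (E)-but-2-enal
Product: 18 1-(2-hydroxy-6-methylphenyl)ethan-1-one, via Michael adduct 16 (not isolated), via cyclohexenone 17 (not isolated)
Conditions: KOt-Bu (10 mol%), t-BuOH, 0 → 60 °C; AcOH, evaporate; DDQ (1.1 equiv), PhMe, 80 °C
Reagents that add atoms: none
Why: Base-catalysed Michael addition/intramolecular aldol condensation (Robinson-type annulation, the diketone analogue of the Hauser salicylate synthesis) fixes the 1,2,3-substitution pattern, and DDQ dehydrogenation aromatises the 2-acylcyclohexenone to the phenol.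

**Step 8**
Reactants: 18 1-(2-hydroxy-6-methylphenyl)ethan-1-one; 19 dimethyl carbonate
Product: 21 4-hydroxy-5-methyl-2H-chromen-2-one, via keto ester 20 (not isolated)
Conditions: NaH (3 equiv), PhMe, 110 °C; aq. HCl
Reagents that add atoms: none
Why: Claisen-type C-methoxycarbonylation of the ketone enolate followed by lactonisation of the phenoxide onto the ester is the standard 4-hydroxycoumarin synthesis.

**Step 9**
Reactants: 13 1-[(4aS,7S,7aR)-1-hydroxy-4,7-dimethyl-1,4a,5,6,7,7a-hexahydrocyclopenta[c]pyran-3-yl]-3-methylbutan-1-one; 21 4-hydroxy-5-methyl-2H-chromen-2-one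
Product: 22 4-hydroxy-5-methyl-3-[(1R,4aS,7S,7aR)-4,7-dimethyl-3-(3-methylbutanoyl)-1,4a,5,6,7,7a-hexahydrocyclopenta[c]pyran-1-yl]-2H-chromen-2-one
Conditions: 21 (1.0 equiv), TsOH·H2O (10 mol%), 4 Å MS, CH2Cl2, rt
Reagents that add atoms: none
Why: Acid-catalysed dehydrative C-alkylation of the 4-hydroxycoumarin (Friedel–Crafts-type C-glycosylation of a lactol) runs through the cyclic oxocarbenium ion of 13, which C3 of 21 attacks on the convex face of the cis-fused bicycle (cis to H7a), and because ionisation is reversible the more stable (1R) epimer accumulates.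

**Step 10**
Reactants: 22 4-hydroxy-5-methyl-3-[(1R,4aS,7S,7aR)-4,7-dimethyl-3-(3-methylbutanoyl)-1,4a,5,6,7,7a-hexahydrocyclopenta[c]pyran-1-yl]-2H-chromen-2-one
Product: 24 2-methoxy-5-methyl-3-[(1R,4aS,7S,7aR)-4,7-dimethyl-3-(3-methylbutanoyl)-1,4a,5,6,7,7a-hexahydrocyclopenta[c]pyran-1-yl]-4H-chromen-4-one, via silver salt 23 (not isolated)
Conditions: Ag2O (1.5 equiv), MeI (5 equiv), PhMe, rt, dark
Reagents that add atoms: iodomethane CI
Why: Silver-salt O-alkylation of the ambident 4-hydroxycoumarin anion should go to the lactone oxygen because O4 is buried between the peri 5-methyl group and the branched C3 substituent, and the neutral conditions spare the acid-labile 2-methoxychromone.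

**Compound list**
1 | rac-7-oxabicyclo[4.1.0]hept-2-ene | C1CC2OC2C=C1 | starting material
2 | (1S,4S)-4-methylcyclohex-2-en-1-ol | O[C@@H]1C=C[C@@H](C)CC1 | intermediate
3 | (1S,2S,3R,4S)-2,3-epoxy-4-methylcyclohexan-1-ol | O[C@@H]1[C@@H]2O[C@@H]2[C@@H](C)CC1 | intermediate
4 | (1S,2S,3R,4S)-2,3-epoxy-4-methylcyclohexyl acetate | CC(=O)O[C@@H]1[C@@H]2O[C@@H]2[C@@H](C)CC1 | intermediate
5 | lithium (1S,2S,5S,6S)-2-acetoxy-6-bromo-5-methylcyclohexan-1-olate | [Li+].CC(=O)O[C@@H]1[C@H]([O-])[C@@H](Br)[C@@H](C)CC1 | intermediate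
6 | (1S,2S,3S)-2-formyl-3-methylcyclopentyl acetate | CC(=O)O[C@H]1CC[C@H](C)[C@@H]1C=O | intermediate
7 | (5S)-5-methylcyclopent-1-ene-1-carbaldehyde | C[C@H]1CCC=C1C=O | intermediate
8 | 4-methylpent-1-yne | C#CCC(C)C | starting material
9 | lithium 4-methylpent-1-yn-1-ide | [Li+].[C-]#CCC(C)C | intermediate
10 | 6-methylhept-3-yne | CCC#CCC(C)C | intermediate
11 | 6-methylheptane-3,4-dione | CCC(=O)C(=O)CC(C)C | intermediate
12 | (1R,2S,5S)-2-methyl-5-(6-methyl-3,4-dioxoheptan-2-yl)cyclopentane-1-carbaldehyde (side-chain C2 epimers) | CC(C)CC(=O)C(=O)C(C)[C@H]1CC[C@H](C)[C@H]1C=O | intermediate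
13 | 1-[(4aS,7S,7aR)-1-hydroxy-4,7-dimethyl-1,4a,5,6,7,7a-hexahydrocyclopenta[c]pyran-3-yl]-3-methylbutan-1-one (anomer mixture) | CC(C)CC(=O)C1=C(C)[C@H]2CC[C@H](C)[C@H]2C(O)O1 | intermediate
14 | pentane-2,4-dione | CC(=O)CC(C)=O | starting material
15 | (E)-but-2-enal | C/C=C/C=O | starting material
16 | 4-acetyl-3-methyl-5-oxohexanal | CC(CC=O)C(C(C)=O)C(C)=O | intermediate
17 | 6-acetyl-5-methylcyclohex-2-en-1-one | CC(=O)C1C(C)CC=CC1=O | intermediate
18 | 1-(2-hydroxy-6-methylphenyl)ethan-1-one | CC(=O)c1c(C)cccc1O | intermediate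
19 | dimethyl carbonate | COC(=O)OC | starting material
20 | methyl 3-(2-hydroxy-6-methylphenyl)-3-oxopropanoate | COC(=O)CC(=O)c1c(C)cccc1O | intermediate
21 | 4-hydroxy-5-methyl-2H-chromen-2-one | Cc1cccc2oc(=O)cc(O)c12 | intermediate
22 | 4-hydroxy-5-methyl-3-[(1R,4aS,7S,7aR)-4,7-dimethyl-3-(3-methylbutanoyl)-1,4a,5,6,7,7a-hexahydrocyclopenta[c]pyran-1-yl]-2H-chromen-2-one | Cc1cccc2oc(=O)c(c(O)c12)[C@@H]1OC(C(=O)CC(C)C)=C(C)[C@H]2CC[C@H](C)[C@H]21 | intermediate
23 | silver 4-olate of 22 | [Ag+].Cc1cccc2oc(=O)c(c([O-])c12)[C@@H]1OC(C(=O)CC(C)C)=C(C)[C@H]2CC[C@H](C)[C@H]21 | intermediate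
24 | 2-methoxy-5-methyl-3-[(1R,4aS,7S,7aR)-4,7-dimethyl-3-(3-methylbutanoyl)-1,4a,5,6,7,7a-hexahydrocyclopenta[c]pyran-1-yl]-4H-chromen-4-one | COc1oc2cccc(C)c2c(=O)c1[C@@H]1OC(C(=O)CC(C)C)=C(C)[C@H]2CC[C@H](C)[C@H]21 | target

**Step count and risks**
Total: 10 steps. Longest linear sequence: 6 steps (1 → 2 → 3 → 6 → 9 → 10).

Step 6 (the proposed new step) is the most likely to fail. The α-branched iminium ion forms slowly, and the diketone may react on its isobutyl side or condense with the catalyst. The fallback uses known chemistry, sets out from 11 and 7 and returns at 13. LiHMDS in THF at −78 °C deprotonates 11 on the ethyl side to give lithium (Z)-6-methyl-4-oxohept-2-en-3-olate F3. This is added at −78 °C to enal 7 precomplexed in toluene with aluminium tris(2,6-diphenylphenoxide), Al(OC6H3Ph2-2,6)3, whose aryloxide pocket blocks the formyl carbon and steers lithium enolates to 1,4-addition anti to the methyl group. Work-up with aqueous NH4Cl gives keto aldehyde 12, which closes to lactol 13 on stirring with Et3N.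

Step 10 is the second risk. The ambident anion may give the 4-methoxycoumarin instead. The fallback sets out from 18 and returns at 24, and fixes the regiochemistry through sulfur. CS2 and KOt-Bu convert 18 into 4-hydroxy-5-methyl-2H-chromene-2-thione F4. TsOH-catalysed coupling with 13, as in step 9, gives the thione analogue of 22 F5. MeI and K2CO3 in acetone methylate only the soft sulfur to give the 2-methylsulfanyl chromone F6. One equivalent of mCPBA at −40 °C gives the 2-methanesulfinyl chromone F7. NaOMe in MeOH at 0 °C then displaces the sulfinyl group by addition–elimination at C2 to give 24.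

Step 3 is the third risk. A hydride shift to the cyclohexanone, acetyl migration in alkoxide 5 or an unfavourable ring flip could divert the rearrangement. The fallback sets out from 2 and returns at 7, and contracts the ring oxidatively from the alkene. TBSCl and imidazole give tert-butyldimethyl{[(1S,4S)-4-methylcyclohex-2-en-1-yl]oxy}silane F1. Thallium trinitrate trihydrate, Tl(NO3)3·3H2O, in MeOH/HC(OMe)3 at 0 °C (oxythallation, then 1,2-alkyl shift with loss of the metal) gives tert-butyl{[(1S,3S)-2-(dimethoxymethyl)-3-methylcyclopentyl]oxy}dimethylsilane F2. Aqueous HCl in THF at 40 °C hydrolyses the acetal, removes the silyl group and dehydrates the aldol to 7.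

**Further compounds**
F1 | step 3 | tert-butyldimethyl{[(1S,4S)-4-methylcyclohex-2-en-1-yl]oxy}silane | CC(C)(C)[Si](C)(C)O[C@@H]1C=C[C@@H](C)CC1
F2 | step 3 | tert-butyl{[(1S,3S)-2-(dimethoxymethyl)-3-methylcyclopentyl]oxy}dimethylsilane | COC(OC)C1[C@@H](C)CC[C@@H]1O[Si](C)(C)C(C)(C)C
F3 | step 6 | lithium (Z)-6-methyl-4-oxohept-2-en-3-olate | [Li+].C/C=C(\[O-])C(=O)CC(C)C
F4 | step 10 | 4-hydroxy-5-methyl-2H-chromene-2-thione | Cc1cccc2oc(=S)cc(O)c12
F5 | step 10 | 4-hydroxy-5-methyl-3-[(1R,4aS,7S,7aR)-4,7-dimethyl-3-(3-methylbutanoyl)-1,4a,5,6,7,7a-hexahydrocyclopenta[c]pyran-1-yl]-2H-chromene-2-thione | Cc1cccc2oc(=S)c(c(O)c12)[C@@H]1OC(C(=O)CC(C)C)=C(C)[C@H]2CC[C@H](C)[C@H]21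
F6 | step 10 | 5-methyl-2-(methylsulfanyl)-3-[(1R,4aS,7S,7aR)-4,7-dimethyl-3-(3-methylbutanoyl)-1,4a,5,6,7,7a-hexahydrocyclopenta[c]pyran-1-yl]-4H-chromen-4-one | CSc1oc2cccc(C)c2c(=O)c1[C@@H]1OC(C(=O)CC(C)C)=C(C)[C@H]2CC[C@H](C)[C@H]21
F7 | step 10 | 2-(methanesulfinyl)-5-methyl-3-[(1R,4aS,7S,7aR)-4,7-dimethyl-3-(3-methylbutanoyl)-1,4a,5,6,7,7a-hexahydrocyclopenta[c]pyran-1-yl]-4H-chromen-4-one | CS(=O)c1oc2cccc(C)c2c(=O)c1[C@@H]1OC(C(=O)CC(C)C)=C(C)[C@H]2CC[C@H](C)[C@H]21
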